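The plan rests on disconnecting the tertiary C3'–O bond of the (E)-3-hydroxy-3-methylbut-1-enyl arm on benzene carbon C3, ortho to the acyloxy-bearing C4. An E alkene C1'=C2' conjugated with the benzene ring, next to a carbinol carbon C3' carrying two methyl groups, is the signature of a prenyl group oxygenated with allylic shift. One Schenck ene reaction with singlet oxygen forms the C3'–O bond, removes a benzylic C1' hydrogen and moves the double bond into conjugation. Its precursor is the complete target skeleton with a plain prenyl group: the methyl cinnamate whose phenol oxygen already carries the (S)-3-acetoxybutanoyl group. Neutral deoxygenation of the hydroperoxide ends the route.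

Key step: step 5

Remarks on the chemistry
- Locants: ring carbons are counted from the acrylate-bearing carbon (C1). C1', C2' and C3' are the arm carbons counted from the ring.
- Configuration: at C3 of the butanoyl chain the priorities are OAc > CH2C(=O) > CH3 > H, and the SMILES reads S. (S)-3-Hydroxybutanoic acid is therefore the correct chiral-pool source, and no bond to this carbon is broken in any step.
- Prenyl installation: iodination followed by cross-coupling is preferred to alkylating the ambident phenoxide with prenyl bromide. That alkylation divides between oxygen, one ortho carbon and both ortho carbons. One extra step buys full positional control and leaves the risk in step 5.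
- Order of events: acylation precedes oxidation. A free phenol would bias the ene reaction towards the unwanted hydroperoxide. After oxidation it would also sit beside an ionisable tertiary allylic alcohol and invite closure to a 2,2-dimethylchromene. No protecting group is needed.

Step 1
Reactants: 1 (S)-3-hydroxybutanoic acid
Product: 2 (S)-3-acetoxybutanoic acid
Conditions: AcCl (3 equiv), neat, 0 °C to rt; volatiles removed in vacuo
Reagents that add atoms: acetyl chloride, CC(=O)Cl
Why: O-acetylation by nucleophilic acyl substitution breaks no bond at the stereocentre, so the S configuration is retained, and only volatile by-products form, so the water-soluble acid needs no aqueous work-up.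

Step 2
Reactants: 3 methyl (E)-4-hydroxycinnamate
Product: 4 methyl (E)-3-(4-hydroxy-3-iodophenyl)acrylate
Conditions: NIS (1.0 equiv), p-TsOH·H2O (10 mol %), MeCN, rt, dark
Reagents that add atoms: N-iodosuccinimide, O=C1CCC(=O)N1I
Why: Electrophilic aromatic iodination is directed by the hydroxyl group to the two equivalent ortho carbons because the para carbon is occupied, one equivalent of reagent and the deactivating first iodine hold back a second substitution, and the ester-conjugated alkene is too electron-poor to compete.

Step 3
Reactants: 4 methyl (E)-3-(4-hydroxy-3-iodophenyl)acrylate; 5 tributyl(3-methylbut-2-en-1-yl)stannane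
Product: 6 methyl (E)-3-[4-hydroxy-3-(3-methylbut-2-en-1-yl)phenyl]acrylate
Conditions: Pd(PPh3)4 (5 mol %), 5 (1.3 equiv), DMF, 80 °C, argon
Reagents that add atoms: none
Why: In this Migita–Kosugi–Stille coupling zerovalent palladium inserts into the C–I bond, the stannane hands over the prenyl group and reductive elimination occurs at the unhindered CH2 terminus of the allyl ligand, so the linear prenyl group ends up only on the iodine-bearing carbon under neutral conditions that the free phenol, the methyl ester and the acrylate alkene tolerate.

Step 4
Reactants: 6 methyl (E)-3-[4-hydroxy-3-(3-methylbut-2-en-1-yl)phenyl]acrylate; 2 (S)-3-acetoxybutanoic acid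
Product: 7 methyl (E)-3-[4-[(S)-3-acetoxybutanoyloxy]-3-(3-methylbut-2-en-1-yl)phenyl]acrylate
Conditions: 2 (1.2 equiv), EDC·HCl (1.3 equiv), DMAP (10 mol %), CH2Cl2, 0 °C to rt
Reagents that add atoms: none
Why: Steglich esterification (carbodiimide activation with DMAP as acyl-transfer catalyst) acylates the phenol, the only nucleophile present, at low temperature and without added amine base, which holds back E1cB loss of acetic acid from the beta-acetoxy acyl unit, and the stereocentre lies beta to the carbonyl group and is carried through unchanged.

Step 5
Reactants: 7 methyl (E)-3-[4-[(S)-3-acetoxybutanoyloxy]-3-(3-methylbut-2-en-1-yl)phenyl]acrylate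
Product: 8 methyl (E)-3-[4-[(S)-3-acetoxybutanoyloxy]-3-[(E)-3-hydroperoxy-3-methylbut-1-en-1-yl]phenyl]acrylate
Conditions: O2 (slow stream), 5,10,15,20-tetraphenylporphyrin (0.5 mol %), CH2Cl2 (passed through basic Al2O3), 0 °C, white LED with 450 nm long-pass filter; evaporation below 25 °C, short silica gel column
Reagents that add atoms: dioxygen, O=O
Why: The photoexcited porphyrin transfers its triplet energy to O2, and the electrophilic singlet oxygen attacks the only electron-rich alkene, the trisubstituted C2'=C3' bond of the prenyl arm, through a perepoxide-like transition structure in which one oxygen binds to C3' while the other takes a benzylic hydrogen from C1', which is the Schenck ene reaction as it is known for prenylated arenes. No ring is closed and no stereocentre is created, because C3' carries two methyl groups, and the remote S centre takes no part. The new C1'=C2' bond should be E, since the C1'–H bond that is broken must stand perpendicular to the alkene plane and the aryl group then turns away from the cis methyl group to escape allylic 1,3-strain. Chemoselectivity follows from electronics and energetics: the acrylate alkene and the disubstituted styrene of the product, on a ring deactivated by the acrylate group and by acylation of the phenol oxygen, react far more slowly with singlet oxygen, and the triplet energy of the porphyrin is too low, and the filtered light too long in wavelength, to isomerise or dimerise the cinnamate. The selectivity that decides the step is the choice between the benzylic hydrogens and the methyl hydrogens, which would lead to a secondary hydroperoxide next to an isopropenyl group; as the transition state is early, the conjugation gained counts for little and a sizeable share of that isomer has to be expected. The substrate helps in that the acyl cap removes the phenolic O–H that would hydrogen-bond to the incoming oxygen and steer it to the methyl side, and the isomers should differ enough in polarity to be separated on silica gel at this stage or after step 6.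

Step 6
Reactants: 8 methyl (E)-3-[4-[(S)-3-acetoxybutanoyloxy]-3-[(E)-3-hydroperoxy-3-methylbut-1-en-1-yl]phenyl]acrylate
Product: 9 methyl (E)-3-[4-[(S)-3-acetoxybutanoyloxy]-3-[(E)-3-hydroxy-3-methylbut-1-en-1-yl]phenyl]acrylate
Conditions: PPh3 (1.05 equiv), CH2Cl2, 0 °C
Reagents that add atoms: none
Why: Triphenylphosphine attacks the terminal oxygen of the hydroperoxide and carries it off as the phosphine oxide (standard hydroperoxide deoxygenation), a fast and neutral reaction that leaves the C3'–O bond, both E alkenes, all three ester groups and the S centre untouched and exposes the ionisable tertiary allylic alcohol to neither acid nor base.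

Compound list
1 | (S)-3-hydroxybutanoic acid | C[C@H](O)CC(=O)O | starting material
2 | (S)-3-acetoxybutanoic acid | C[C@H](OC(C)=O)CC(=O)O | intermediate
3 | methyl (E)-4-hydroxycinnamate | COC(=O)/C=C/c1ccc(O)cc1 | starting material
4 | methyl (E)-3-(4-hydroxy-3-iodophenyl)acrylate | COC(=O)/C=C/c1ccc(O)c(I)c1 | intermediate
5 | tributyl(3-methylbut-2-en-1-yl)stannane | CCCC[Sn](CCCC)(CCCC)CC=C(C)C | starting material
6 | methyl (E)-3-[4-hydroxy-3-(3-methylbut-2-en-1-yl)phenyl]acrylate | COC(=O)/C=C/c1ccc(O)c(CC=C(C)C)c1 | intermediate
7 | methyl (E)-3-[4-[(S)-3-acetoxybutanoyloxy]-3-(3-methylbut-2-en-1-yl)phenyl]acrylate | COC(=O)/C=C/c1ccc(OC(=O)C[C@H](C)OC(C)=O)c(CC=C(C)C)c1 | intermediate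
8 | methyl (E)-3-[4-[(S)-3-acetoxybutanoyloxy]-3-[(E)-3-hydroperoxy-3-methylbut-1-en-1-yl]phenyl]acrylate | COC(=O)/C=C/c1ccc(OC(=O)C[C@H](C)OC(C)=O)c(/C=C/C(C)(C)OO)c1 | intermediate
9 | methyl (E)-3-[4-[(S)-3-acetoxybutanoyloxy]-3-[(E)-3-hydroxy-3-methylbut-1-en-1-yl]phenyl]acrylate | COC(=O)/C=C/c1ccc(OC(=O)C[C@H](C)OC(C)=O)c(/C=C/C(C)(C)O)c1 | target

Total step count: 6
Longest linear sequence: 5 steps (3 to 4 to 6 to 7 to 8 to 9, steps 2 to 6); step 1 is a one-step side branch.

Steps most likely to fail

**Risk 1, step 5.**
- What may go wrong: the site selectivity of hydrogen abstraction may be poor (methyl C–H against benzylic C–H). The allylic hydroperoxide may also rearrange allylically or fragment under traces of acid while it is purified.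
- Fallback: it sets out from 7 and returns at 9, passing by 8, by hydroxyselenation and selenoxide elimination.
- N-(Phenylselanyl)phthalimide, water and catalytic camphorsulfonic acid in CH2Cl2 at rt should add PhSe to C2' and OH to the tertiary C3' in the Markovnikov sense. This gives methyl (E)-3-[4-[(S)-3-acetoxybutanoyloxy]-3-[3-hydroxy-3-methyl-2-(phenylselanyl)butyl]phenyl]acrylate F1, as epimers at C2', which is of no consequence.
- mCPBA (1.0 equiv) in CH2Cl2 at −78 °C should oxidise selenium to methyl (E)-3-[4-[(S)-3-acetoxybutanoyloxy]-3-[3-hydroxy-3-methyl-2-(phenylseleninyl)butyl]phenyl]acrylate F2. On warming to rt with 2,6-lutidine this undergoes syn elimination.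
- C3' carries no hydrogen, so only a benzylic C1' hydrogen can be lost. The regiochemistry is therefore fixed by constitution rather than by a rate ratio, and the E alkene of 9 is the expected outcome.

**Risk 2, step 4.**
- What may go wrong: base-induced loss of acetic acid from the activated beta-acetoxy acyl unit may occur during or after acyl transfer, and the activated acid may rearrange to an unreactive N-acyl urea.
- Fallback: it sets out from 1 and 6 and returns at 7. A silyl ether, a far poorer leaving group, stands in for the acetate during the acylation, and the acetate is introduced last.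
- 1 is silylated twice (TBSCl, imidazole, DMF) to tert-butyldimethylsilyl (S)-3-(tert-butyldimethylsilyloxy)butanoate F3.
- The silyl ester alone is cleaved (K2CO3, MeOH–THF–H2O, then pH 4) to (S)-3-(tert-butyldimethylsilyloxy)butanoic acid F4.
- F4 is coupled with 6 (EDC·HCl, DMAP, CH2Cl2, 0 °C) to methyl (E)-3-[4-[(S)-3-(tert-butyldimethylsilyloxy)butanoyloxy]-3-(3-methylbut-2-en-1-yl)phenyl]acrylate F5.
- HF·pyridine in THF at 0 °C should free methyl (E)-3-[4-[(S)-3-hydroxybutanoyloxy]-3-(3-methylbut-2-en-1-yl)phenyl]acrylate F6.
- Ac2O in pyridine at 0 °C then gives 7.

**Risk 3, step 3.**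
- What may go wrong: coupling may occur through the tertiary terminus of the allyl ligand, palladium hydride species may move the double bond into conjugation, and the acidic phenol may protodestannylate the reagent.
- Fallback: it sets out from 3 and returns at 6 by an aromatic Claisen rearrangement, which needs no halide and no tin.
- 3 is O-alkylated with 3-chloro-3-methylbut-1-yne (DBU, CuCl2 cat., MeCN, 0 °C) to methyl (E)-3-[4-(2-methylbut-3-yn-2-yloxy)phenyl]acrylate F7.
- Semihydrogenation (H2, Pd/CaCO3 poisoned with Pb(OAc)2, quinoline, EtOAc) gives methyl (E)-3-[4-(2-methylbut-3-en-2-yloxy)phenyl]acrylate F8.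
- Heating in xylene at about 140 °C triggers the [3,3] shift. The shift inverts the allyl unit so that its CH2 terminus binds to an ortho carbon, and rearomatisation gives 6.
- Only one allyl unit is present and the para carbon is blocked, so double prenylation and positional isomers are excluded.

Further compounds
F1 | step 5 | methyl (E)-3-[4-[(S)-3-acetoxybutanoyloxy]-3-[3-hydroxy-3-methyl-2-(phenylselanyl)butyl]phenyl]acrylate | COC(=O)/C=C/c1ccc(OC(=O)C[C@H](C)OC(C)=O)c(CC([Se]c2ccccc2)C(C)(C)O)c1
F2 | step 5 | methyl (E)-3-[4-[(S)-3-acetoxybutanoyloxy]-3-[3-hydroxy-3-methyl-2-(phenylseleninyl)butyl]phenyl]acrylate | COC(=O)/C=C/c1ccc(OC(=O)C[C@H](C)OC(C)=O)c(CC([Se](=O)c2ccccc2)C(C)(C)O)c1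
F3 | step 4 | tert-butyldimethylsilyl (S)-3-(tert-butyldimethylsilyloxy)butanoate | C[C@H](O[Si](C)(C)C(C)(C)C)CC(=O)O[Si](C)(C)C(C)(C)C
F4 | step 4 | (S)-3-(tert-butyldimethylsilyloxy)butanoic acid | C[C@H](O[Si](C)(C)C(C)(C)C)CC(=O)O
F5 | step 4 | methyl (E)-3-[4-[(S)-3-(tert-butyldimethylsilyloxy)butanoyloxy]-3-(3-methylbut-2-en-1-yl)phenyl]acrylate | COC(=O)/C=C/c1ccc(OC(=O)C[C@H](C)O[Si](C)(C)C(C)(C)C)c(CC=C(C)C)c1
F6 | step 4 | methyl (E)-3-[4-[(S)-3-hydroxybutanoyloxy]-3-(3-methylbut-2-en-1-yl)phenyl]acrylate | COC(=O)/C=C/c1ccc(OC(=O)C[C@H](C)O)c(CC=C(C)C)c1
F7 | step 3 | methyl (E)-3-[4-(2-methylbut-3-yn-2-yloxy)phenyl]acrylate | COC(=O)/C=C/c1ccc(OC(C)(C)C#C)cc1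
F8 | step 3 | methyl (E)-3-[4-(2-methylbut-3-en-2-yloxy)phenyl]acrylate | COC(=O)/C=C/c1ccc(OC(C)(C)C=C)cc1
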